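If a flask stops with both partners still present, I reasoned, then forward and back rates may have come level, and dividing one rate by the other leaves a number with no time in it. So I first asked whether the two earlier runs had stopped that way.

| flask | substrate | reagent | remark | time |
|---|---|---|---|---|
| midnight | 0.35 M | 0.15 M (fed, over 20 s) | run made earlier; the fed solution adds 0.25 times the starting volume |  |
| noon | 0.55 M | 0.15 M (fed, over 20 s) | run made earlier; the fed solution adds 0.25 times the starting volume |  |
| flask | 0.25 M | 0.150 M (fed, over 20 s) | the fed solution adds 0.25 times the starting volume | 20 min |

- midnight (time / min: substrate / %, target / %): 0.667: 79.6, 11.6; 2.00: 68.2, 27.6; 3.00: 64.8, 33.0; 5.00: 62.7, 35.5; 8.00: 61.3, 34.6; 10.0: 61.9, 34.7; 12.0: 62.7, 34.4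
- noon (time / min: substrate / %, target / %): 1.00: 79.3, 13.6; 1.33: 78.8, 17.4; 2.00: 76.8, 20.7; 3.00: 75.2, 23.0; 5.00: 74.7, 24.0; 8.00: 74.1, 23.4; 12.0: 74.6, 23.9

(standard deviation of a reading: 0.5 percentage points)

1. the state of affairs at 20 min: stopped, and by what, or still going (it is still moving / all of the substrate has reacted / the reagent has run out first / forward and back rates have come level)
2. how much of the substrate has reacted by 20 min
3. how much target there is at 20 min, in percent of the substrate charged
4. how much adduct there is at 20 min, in percent of the substrate charged

- every charge counts on the volume at the start, and the solution that is fed holds the whole dose
- what was read earlier has a scatter of 0.5 percentage points, one standard deviation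
- the reaction counts as stopped when no species that holds the substrate changes by six tenths of a point or more over the second half of the time

The reagent charge allowed 42.9 % of the substrate to react at midnight and 27.3 % at noon. The substrate readings, level from 5.00 min onwards, averaged 62.1 % and 74.5 % left. The midnight flask had therefore reacted less than its reagent allowed, keeping 11.7 % of its reagent, and the noon flask kept 6.38 %, yet neither moved further.

That gave me two independent ways to one number, from different substrate charges: midnight gave 43.4 /M and noon 44.8 /M. Noon is the shakier, its margin under the cap being 1.7 percentage points against a scatter of 0.5 points, less than the 5 points at midnight, but the two agree. I trusted their mean, 44.1 /M, and called it the balance number, an apparent equilibrium constant: the reacted share divided by the share of substrate left, the share of reagent left and the reagent charge on the fed volume.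

In the flask the reagent is again the limiting reagent. Holding the balance number there, I solved for 49.1 % reacted, and the flask has more time than the runs took to level. The gap between substrate lost and target found, which I read as adduct, was 8.06 % of the reacted share at midnight and 6.92 % at noon, so I expected 3.68 % adduct and 45.4 % target.

The forecast, holding that “the reaction still stops, which means equilibrium”, gave 49.5 % reacted, a little above mine, with 45.7 % target and 3.8 % adduct, and its verdict was: forward and back rates have come level.

The flask gave 48.6 % reacted, 45.6 % target and 3.04 % adduct, with this verdict: forward and back rates have come level. Left until 200 min, it still stood at 48.6 % reacted.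

    substrate + reagent ⇌ adduct (K = 2.60 /M, k = 0.250 /M/s)
    adduct ⇌ target (K = 15.0, k = 0.0420 /s)

The flask kept less of its reagent, 19 %, than of its substrate, 51 %. Put into the same flask with 0.26 M of reagent, the balance number of 44.1 /M reckons 73.1 % reacted, and that flask gave 72.4 %.

The runs are calculated with constants of no real substance, and the scatter is random.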